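**Retrosynthetic overview**
1. Target 14 is (S)-hesperetin with C-prenyl groups at C8 (ring A) and C2' (ring B). Rings A, B and C and the C2 stereocentre all come from (S)-hesperetin 1, so no ring is formed and only two skeletal C–C bonds are made.
2. Feature used: on ring A, C8 is para to O5, with C6 as the ortho carbon between them. On ring B, C2' is the only hydrogen-bearing carbon ortho to O3', because C4' carries OMe. Both prenyl groups can therefore be placed on oxygen and moved to carbon by [3,3] shifts.
3. 14 ⇐ 13 (O7 desilylation) ⇐ 8 by a one-flask double rearrangement: Claisen shift O5→C6 then Cope shift C6→C8 (bond C8–C1''), and ortho-Claisen shift O3'→C2' of a 1,1-dimethylallyl ether (bond C2'–C1''').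
4. 8 ⇐ 1 by O7 silylation, palladium-catalysed O3' tert-prenylation with carbonate 5 (made from 2-methylbut-3-en-2-ol 3), and Mitsunobu prenylation of O5 with prenol 7.

Key step: step 5

Assumption: (S)-hesperetin 1 is used as the single enantiomer (a commercial lot is checked by chiral HPLC and enriched by preparative chiral chromatography if partly racemic); flavanone numbering is used throughout (ring C O1–C4, ring A C5–C8, ring B C1'–C6').

**Step 1**
Reactants: 1 (S)-hesperetin
Product: 2 (S)-7-O-triisopropylsilylhesperetin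
Conditions: TIPSCl (1.05 equiv), imidazole (2.2 equiv), DMF, 0 °C
Reagents that add atoms: triisopropylsilyl chloride (TIPSCl), CC(C)[Si](Cl)(C(C)C)C(C)C
Why: In this imidazole-mediated silylation of a phenol, the 7-OH (para to the C4 carbonyl) is the most acidic and least hindered hydroxyl, the 5-OH is tied up in a hydrogen bond to C4=O and the guaiacol-type 3'-OH is less acidic, so one equivalent of the bulky silyl chloride should go to O7.

**Step 2**
Reactants: 3 2-methylbut-3-en-2-ol
Product: 5 tert-butyl 2-methylbut-3-en-2-yl carbonate, via lithium 2-methylbut-3-en-2-olate 4 (not isolated)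
Conditions: n-BuLi (1.05 equiv), THF, −78 to 0 °C; then Boc2O (1.2 equiv), 0 °C to rt; water work-up
Reagents that add atoms: di-tert-butyl dicarbonate (Boc2O), CC(C)(C)OC(=O)OC(=O)OC(C)(C)C; n-butyllithium, [Li]CCCC (supplies only the lithium of 4)
Why: This is an alkoxycarbonylation of a lithium alkoxide, in which deprotonation makes the hindered tertiary alcohol nucleophilic enough to attack Boc2O and the expelled tert-butyl carbonate ion collapses to CO2 and tert-butoxide.

**Step 3**
Reactants: 2 (S)-7-O-triisopropylsilylhesperetin; 5 tert-butyl 2-methylbut-3-en-2-yl carbonate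
Product: 6 (S)-3'-O-(1,1-dimethylallyl)-7-O-triisopropylsilylhesperetin
Conditions: Pd(PPh3)4 (5 mol%), 5 (1.5 equiv), degassed THF, 0 to 4 °C
Reagents that add atoms: none
Why: In this Tsuji–Trost O-allylation, zerovalent palladium ionises the tertiary carbonate with loss of CO2 to a 1,1-dimethyl-π-allyl complex and tert-butoxide, which deprotonates the free 3'-OH, and the phenoxide attacks the more substituted allyl terminus under kinetic control at low temperature to give the branched ether while the hydrogen-bonded 5-OH stays out.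

**Step 4**
Reactants: 6 (S)-3'-O-(1,1-dimethylallyl)-7-O-triisopropylsilylhesperetin; 7 3-methylbut-2-en-1-ol (prenol)
Product: 8 (S)-5-O-prenyl-3'-O-(1,1-dimethylallyl)-7-O-triisopropylsilylhesperetin
Conditions: 7 (1.5 equiv), PPh3 (1.5 equiv), DIAD (1.5 equiv, added last), THF, 0 °C to rt
Reagents that add atoms: none
Why: In this Mitsunobu etherification the 5-OH, the only remaining hydroxyl, is acidic enough to protonate the phosphine–azodicarboxylate adduct, and its phenoxide displaces the primary allylic oxyphosphonium ion at carbon without the carbonate bases that could open ring C or strip the silyl ether.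

**Step 5**
Reactants: 8 (S)-5-O-prenyl-3'-O-(1,1-dimethylallyl)-7-O-triisopropylsilylhesperetin
Product: 13 (S)-8,2'-diprenyl-7-O-triisopropylsilylhesperetin, via C6 dienone 9 (not isolated), via C8 dienone 10 (not isolated), via ring A rearranged ether 11 (not isolated), via C2' dienone 12 (not isolated)
Conditions: Eu(fod)3 [europium tris(6,6,7,7,8,8,8-heptafluoro-2,2-dimethyl-3,5-octanedionate)] (0.2 equiv), dry PhMe, sealed tube, 70 °C then 120 °C
Reagents that add atoms: none
Why: Trivalent europium, held in a chelate by C4=O and O5, polarises the O5–allyl bond and should trigger an aromatic Claisen [3,3] shift to C6 (dienone 9, reversed prenyl group), after which a Cope [3,3] shift across C7=C8 carries the group to C8 with normal prenyl connectivity (dienone 10) and enolisation restores the hydrogen-bonded 5-OH (11). On further heating the tertiary allyl ether of ring B should undergo an ortho-Claisen [3,3] shift to C2' (dienone 12), which enolises to the 3'-OH of 13. The closest known reactions are the lanthanide-catalysed Claisen–Cope (para-Claisen) rearrangement of 5-O-prenylflavanones to 8-prenylflavanones and the thermal ortho-Claisen rearrangement of aryl 1,1-dimethylallyl ethers of isovanillin-type phenols. No ring is closed and no stereocentre is created: the sp3 ring carbons of 9, 10 and 12 are transient and become aromatic again, and C2 is left alone because the medium holds neither base nor protic acid that could open ring C. The selectivity needed is positional: on ring A the Cope shift must outrun enolisation of 9, which the aprotic medium, the europium chelate of the C4/C5 dicarbonyl unit of 9 and the relief of crowding at the quaternary carbon wedged between C5=O and the C7 silyloxy group should favour; on ring B a shift to C4' is unproductive because that carbon carries OMe and cannot lose a proton (the adduct reverts or at most passes slowly on to C6'), so C2' should be the outlet.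

**Step 6**
Reactants: 13 (S)-8,2'-diprenyl-7-O-triisopropylsilylhesperetin
Product: 14 (2S)-5,7-dihydroxy-2-[3-hydroxy-4-methoxy-2-(3-methylbut-2-en-1-yl)phenyl]-8-(3-methylbut-2-en-1-yl)chroman-4-one (target)
Conditions: Bu4NF (1.2 equiv), AcOH (1.5 equiv), THF, 0 °C
Reagents that add atoms: none
Why: In this fluoride-induced cleavage of an aryl silyl ether, the strong Si–F bond and the good 7-phenoxide leaving group (para to C4=O) should make the reaction fast at 0 °C, and acetic acid keeps the medium from becoming basic enough to open ring C to the chalcone and racemise C2.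

**Compound list**
1 | (S)-hesperetin, (2S)-5,7-dihydroxy-2-(3-hydroxy-4-methoxyphenyl)chroman-4-one | COc1ccc([C@@H]2CC(=O)c3c(O)cc(O)cc3O2)cc1O | starting material
2 | (S)-7-O-triisopropylsilylhesperetin | COc1ccc([C@@H]2CC(=O)c3c(O)cc(O[Si](C(C)C)(C(C)C)C(C)C)cc3O2)cc1O | intermediate
3 | 2-methylbut-3-en-2-ol | C=CC(C)(C)O | starting material
4 | lithium 2-methylbut-3-en-2-olate | [Li+].[O-]C(C)(C)C=C | intermediate
5 | tert-butyl 2-methylbut-3-en-2-yl carbonate | C=CC(C)(C)OC(=O)OC(C)(C)C | intermediate
6 | (S)-3'-O-(1,1-dimethylallyl)-7-O-triisopropylsilylhesperetin | COc1ccc([C@@H]2CC(=O)c3c(O)cc(O[Si](C(C)C)(C(C)C)C(C)C)cc3O2)cc1OC(C)(C)C=C | intermediate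
7 | 3-methylbut-2-en-1-ol (prenol) | CC(C)=CCO | starting material
8 | (S)-5-O-prenyl-3'-O-(1,1-dimethylallyl)-7-O-triisopropylsilylhesperetin | COc1ccc([C@@H]2CC(=O)c3c(OCC=C(C)C)cc(O[Si](C(C)C)(C(C)C)C(C)C)cc3O2)cc1OC(C)(C)C=C | intermediate
9 | C6 dienone: (2S)-6-(2-methylbut-3-en-2-yl)-5-oxo-5,6-dihydro tautomer of ring A (C6 unassigned, transient), ring B ether unchanged | COc1ccc([C@@H]2CC(=O)C3=C(O2)C=C(O[Si](C(C)C)(C(C)C)C(C)C)C(C(C)(C)C=C)C3=O)cc1OC(C)(C)C=C | intermediate
10 | C8 dienone: (2S)-8-(3-methylbut-2-enyl)-5-oxo-5,8-dihydro tautomer of ring A (C8 unassigned, transient), ring B ether unchanged | COc1ccc([C@@H]2CC(=O)C3=C(O2)C(CC=C(C)C)C(O[Si](C(C)C)(C(C)C)C(C)C)=CC3=O)cc1OC(C)(C)C=C | intermediate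
11 | ring A rearranged ether: (S)-3'-O-(1,1-dimethylallyl)-8-prenyl-7-O-triisopropylsilylhesperetin | COc1ccc([C@@H]2CC(=O)c3c(O)cc(O[Si](C(C)C)(C(C)C)C(C)C)c(CC=C(C)C)c3O2)cc1OC(C)(C)C=C | intermediate
12 | C2' dienone: ring B as 4'-methoxy-2'-(3-methylbut-2-enyl)-3'-oxocyclohexa-4',6'(1')-diene (C2' unassigned, transient), ring A as in 11 | COC1=CC=C([C@@H]2CC(=O)c3c(O)cc(O[Si](C(C)C)(C(C)C)C(C)C)c(CC=C(C)C)c3O2)C(CC=C(C)C)C1=O | intermediate
13 | (S)-8,2'-diprenyl-7-O-triisopropylsilylhesperetin | COc1ccc([C@@H]2CC(=O)c3c(O)cc(O[Si](C(C)C)(C(C)C)C(C)C)c(CC=C(C)C)c3O2)c(CC=C(C)C)c1O | intermediate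
14 | (2S)-5,7-dihydroxy-2-[3-hydroxy-4-methoxy-2-(3-methylbut-2-en-1-yl)phenyl]-8-(3-methylbut-2-en-1-yl)chroman-4-one | COc1ccc([C@@H]2CC(=O)c3c(O)cc(O)c(CC=C(C)C)c3O2)c(CC=C(C)C)c1O | target

**Step count**
Total: 6 steps. Longest linear sequence: 5 steps (1 → 2 → 6 → 8 → 13 → 14, steps 1, 3, 4, 5 and 6); step 2 is a one-step side branch.

**Steps most likely to fail**

Step 5. The C6 dienone may enolise before the Cope shift, leaving the allyl group at C6 in its reversed form. The Lewis acid may ionise the tertiary allyl ether at the temperature the ring B shift needs, so the group is lost as isoprene. The freed ortho-prenyl phenol may also cyclise onto its own alkene. The fallback decouples the two shifts. Setting out from 6, thermolysis without any Lewis acid (xylene, 130 °C) should bring about the ring B ortho-Claisen shift alone and give (S)-2'-prenyl-7-O-triisopropylsilylhesperetin F1. The 3'-OH is then capped (TBSCl, imidazole, DMF) to give (S)-3'-O-tert-butyldimethylsilyl-2'-prenyl-7-O-triisopropylsilylhesperetin F2. Mitsunobu reaction with 7 (PPh3, DIAD, THF) gives (S)-3'-O-tert-butyldimethylsilyl-5-O-prenyl-2'-prenyl-7-O-triisopropylsilylhesperetin F3. Eu(fod)3 (0.1 equiv) in toluene at 60–70 °C, the window in which the Claisen–Cope relay of 5-O-prenylflavanones is established, should give (S)-3'-O-tert-butyldimethylsilyl-8,2'-diprenyl-7-O-triisopropylsilylhesperetin F4. Bu4NF/AcOH (2.5 equiv, THF, 0 °C) removes both silyl groups and the sequence rejoins the route at the target 14.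

Step 3. Palladium may re-ionise the tertiary ether so that it drifts to the linear prenyl ether, allylation may compete at O5, or the alkoxide formed may attack the silyl ether. The fallback builds the tertiary ether as an alkyne that cannot ionise on palladium. Setting out from 2, copper-catalysed O-alkylation with 3-chloro-3-methylbut-1-yne (DBU 1.3 equiv, CuCl2·2H2O cat., dry MeCN, −5 °C) should give (S)-3'-O-(1,1-dimethylpropargyl)-7-O-triisopropylsilylhesperetin F5. Semi-hydrogenation of the terminal alkyne (H2, Pd on CaCO3 poisoned with Pb(OAc)2, quinoline, EtOAc) rejoins the route at 6.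

Step 1. Silylation may spread over O7 and O3' (mono- and bis-silyl mixtures) or the silyl group may migrate. The fallback uses a temporary acyl group and moves the silylation to a stage where only one free phenol is left. Setting out from 1, BzCl (1.0 equiv), pyridine, CH2Cl2, −20 °C should acylate the most acidic phenol and give (S)-7-O-benzoylhesperetin F6. The conditions of step 3 with carbonate 5 give (S)-7-O-benzoyl-3'-O-(1,1-dimethylallyl)hesperetin F7. Aminolysis of the activated aryl ester (n-BuNH2, THF, 0 °C) gives (S)-3'-O-(1,1-dimethylallyl)hesperetin F8, in which the 7-OH is the only phenol not locked in a hydrogen bond. TIPSCl/imidazole in DMF at 0 °C then rejoins the route at 6.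

**Further compounds**
F1 | step 5 | (S)-2'-prenyl-7-O-triisopropylsilylhesperetin | COc1ccc([C@@H]2CC(=O)c3c(O)cc(O[Si](C(C)C)(C(C)C)C(C)C)cc3O2)c(CC=C(C)C)c1O
F2 | step 5 | (S)-3'-O-tert-butyldimethylsilyl-2'-prenyl-7-O-triisopropylsilylhesperetin | COc1ccc([C@@H]2CC(=O)c3c(O)cc(O[Si](C(C)C)(C(C)C)C(C)C)cc3O2)c(CC=C(C)C)c1O[Si](C)(C)C(C)(C)C
F3 | step 5 | (S)-3'-O-tert-butyldimethylsilyl-5-O-prenyl-2'-prenyl-7-O-triisopropylsilylhesperetin | COc1ccc([C@@H]2CC(=O)c3c(OCC=C(C)C)cc(O[Si](C(C)C)(C(C)C)C(C)C)cc3O2)c(CC=C(C)C)c1O[Si](C)(C)C(C)(C)C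
F4 | step 5 | (S)-3'-O-tert-butyldimethylsilyl-8,2'-diprenyl-7-O-triisopropylsilylhesperetin | COc1ccc([C@@H]2CC(=O)c3c(O)cc(O[Si](C(C)C)(C(C)C)C(C)C)c(CC=C(C)C)c3O2)c(CC=C(C)C)c1O[Si](C)(C)C(C)(C)C
F5 | step 3 | (S)-3'-O-(1,1-dimethylpropargyl)-7-O-triisopropylsilylhesperetin | COc1ccc([C@@H]2CC(=O)c3c(O)cc(O[Si](C(C)C)(C(C)C)C(C)C)cc3O2)cc1OC(C)(C)C#C
F6 | step 1 | (S)-7-O-benzoylhesperetin | COc1ccc([C@@H]2CC(=O)c3c(O)cc(OC(=O)c4ccccc4)cc3O2)cc1O
F7 | step 1 | (S)-7-O-benzoyl-3'-O-(1,1-dimethylallyl)hesperetin | COc1ccc([C@@H]2CC(=O)c3c(O)cc(OC(=O)c4ccccc4)cc3O2)cc1OC(C)(C)C=C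
F8 | step 1 | (S)-3'-O-(1,1-dimethylallyl)hesperetin | COc1ccc([C@@H]2CC(=O)c3c(O)cc(O)cc3O2)cc1OC(C)(C)C=C
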